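**Retrosynthetic overview**

1. Numbering: the chlorinated isoflavone carries rings A/C/B (atoms unprimed, aryl C1'–C4'); the second isoflavone carries rings A''/C''/B'' (atoms double-primed). The ether carbon C8'' lies between C7''–OH and C8a''–O1'', just as C8–Cl lies between C7–OH and C8a–O1. Without their pyranone rings, both A rings are therefore 2-substituted resorcinols whose two open positions are equivalent.
2. Key disconnection (last step): the whole pyranone ring C'' (bonds C4''–C4a'', C2''–C3'', O1''–C2'') is removed together with ring B''. This leads to the symmetric 2-aryloxyresorcinol 8, 4-hydroxyphenylacetic acid 9 and one carbon from DMF: three components, one pot, no protecting groups.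
3. 8 ⇐ 7 (demethylation) ⇐ aryl bromide 5 + 2,6-dimethoxyphenol 6 by Ullmann-type etherification. The doubly ortho-flanked ether bond is thus formed on a cheap symmetric phenol, not between two isoflavones.
4. 5 ⇐ 4 ⇐ 2-chlororesorcinol 1 + 4-bromophenylacetic acid 2 + DMF, by the same three-component annulation (ring C).
5. Order of ring formation: ring C (step 1), diaryl ether (step 3), ring C'' (step 5).

Key step: step 5

Remark: the target has no stereocentre, no stereogenic double bond and no hindered axis (the diaryl ether rotates freely); it is achiral, so no stereocontrol is needed.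
Remark: BF3·OEt2 serves as Lewis-acidic solvent in steps 1 and 5 and is treated as medium, not as a consumed reagent.

**Route**

Step 1
Reactants: 1 2-chlororesorcinol (2-chlorobenzene-1,3-diol); 2 4-bromophenylacetic acid
Product: 4 3-(4-bromophenyl)-8-chloro-7-hydroxy-4H-chromen-4-one, via bromo deoxybenzoin 3 (not isolated)
Conditions: BF3·OEt2 (neat), 85 °C; then DMF, MsCl, 70 °C; aq. NaOAc work-up
Reagents that add atoms: N,N-dimethylformamide, CN(C)C=O
Why: Friedel–Crafts (Fries-type) C-acylation of the resorcinol at C4 (ortho and para to the two OH groups, both open positions being equivalent) should give deoxybenzoin 3, whose methylene is then formylated by the DMF/MsCl iminium salt (Vilsmeier-type) and closed by the ortho-OH with loss of dimethylamine, the established one-pot route to unprotected 7-hydroxyisoflavones.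

Step 2
Reactants: 4 3-(4-bromophenyl)-8-chloro-7-hydroxy-4H-chromen-4-one
Product: 5 3-(4-bromophenyl)-8-chloro-7-methoxy-4H-chromen-4-one
Conditions: MeI, K2CO3, acetone, reflux
Reagents that add atoms: iodomethane, CI
Why: Williamson etherification of the only phenol (the acidic 7-OH) masks it so that it cannot compete as a nucleophile in the copper step, and the methyl group leaves together with the other two in step 4.

Step 3
Reactants: 5 3-(4-bromophenyl)-8-chloro-7-methoxy-4H-chromen-4-one; 6 2,6-dimethoxyphenol
Product: 7 8-chloro-3-[4-(2,6-dimethoxyphenoxy)phenyl]-7-methoxy-4H-chromen-4-one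
Conditions: CuI (10 mol%), picolinic acid (20 mol%), anhydrous K3PO4, DMSO, 95 °C, argon
Reagents that add atoms: none
Why: Ullmann-type Cu(I)/picolinate C–O coupling under conditions suited to di-ortho-substituted phenols should engage the unhindered C4'–Br, whereas the hindered, electron-rich C8–Cl is inert to copper at this temperature.

Step 4
Reactants: 7 8-chloro-3-[4-(2,6-dimethoxyphenoxy)phenyl]-7-methoxy-4H-chromen-4-one
Product: 8 8-chloro-3-[4-(2,6-dihydroxyphenoxy)phenyl]-7-hydroxy-4H-chromen-4-one
Conditions: BBr3 (excess), CH2Cl2, −78 °C to rt; ice-water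
Reagents that add atoms: none
Why: BBr3 cleaves aryl methyl ethers by O-coordination and SN2 attack of bromide on the methyl groups, while the diaryl ether, the C–Cl bond and the chromenone are inert, so all three phenols should be released in one operation.

Step 5
Reactants: 8 8-chloro-3-[4-(2,6-dihydroxyphenoxy)phenyl]-7-hydroxy-4H-chromen-4-one; 9 4-hydroxyphenylacetic acid
Product: 11 bisoflavolin J, via tetrahydroxy deoxybenzoin 10 (not isolated)
Conditions: BF3·OEt2 (neat), 85 °C; then DMF, MsCl, 70 °C; aq. NaOAc work-up
Reagents that add atoms: N,N-dimethylformamide, CN(C)C=O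
Why: BF3 activates acid 9 and C-acylates the 2-aryloxyresorcinol ring of 8 at C4 (Friedel–Crafts/Fries-type, through the aryl ester and the BF2 chelate) to give deoxybenzoin 10; its methylene is then formylated by the DMF/MsCl iminium salt (Vilsmeier-type) and the ortho-OH closes the ring with loss of dimethylamine. The closest known reaction type is the one-pot BF3·OEt2/DMF/MsCl synthesis of unprotected polyhydroxyisoflavones from resorcinols or pyrogallol and arylacetic acids, already used in step 1. Ring C'' closes by 6-endo-trig attack of the phenol oxygen (future O1'') on the aminomethylene carbon (future C2''), followed by elimination of the amine. No stereocentre is formed. The step needs acylation on the resorcinol ring only, which is secured because the free resorcinol is by far the most nucleophilic arene present (ring A is an acyl-deactivated phenol, ring B only an aryl ether). It also needs a single regioisomer, which is secured because C4 and C6 of the 2-aryloxyresorcinol are equivalent and only the OH ortho to the new ketone can cyclise, so the ether must end up at C8'' and the free OH at C7''.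

**Compound list**

1 | 2-chlororesorcinol (2-chlorobenzene-1,3-diol) | Oc1cccc(O)c1Cl | starting material
2 | 4-bromophenylacetic acid | OC(=O)Cc1ccc(Br)cc1 | starting material
3 | 2-(4-bromophenyl)-1-(3-chloro-2,4-dihydroxyphenyl)ethan-1-one | O=C(Cc1ccc(Br)cc1)c1ccc(O)c(Cl)c1O | intermediate (not isolated)
4 | 3-(4-bromophenyl)-8-chloro-7-hydroxy-4H-chromen-4-one | O=c1c(-c2ccc(Br)cc2)coc2c(Cl)c(O)ccc12 | intermediate
5 | 3-(4-bromophenyl)-8-chloro-7-methoxy-4H-chromen-4-one | COc1ccc2c(=O)c(-c3ccc(Br)cc3)coc2c1Cl | intermediate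
6 | 2,6-dimethoxyphenol | COc1cccc(OC)c1O | starting material
7 | 8-chloro-3-[4-(2,6-dimethoxyphenoxy)phenyl]-7-methoxy-4H-chromen-4-one | COc1ccc2c(=O)c(-c3ccc(Oc4c(OC)cccc4OC)cc3)coc2c1Cl | intermediate
8 | 8-chloro-3-[4-(2,6-dihydroxyphenoxy)phenyl]-7-hydroxy-4H-chromen-4-one | Oc1ccc2c(=O)c(-c3ccc(Oc4c(O)cccc4O)cc3)coc2c1Cl | intermediate
9 | 4-hydroxyphenylacetic acid | OC(=O)Cc1ccc(O)cc1 | starting material
10 | 8-chloro-3-[4-[2,6-dihydroxy-3-[2-(4-hydroxyphenyl)acetyl]phenoxy]phenyl]-7-hydroxy-4H-chromen-4-one | Oc1ccc2c(=O)c(-c3ccc(Oc4c(O)ccc(C(=O)Cc5ccc(O)cc5)c4O)cc3)coc2c1Cl | intermediate (not isolated)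
11 | bisoflavolin J | O=c1c(-c2ccc(Oc3c(O)ccc4c(=O)c(-c5ccc(O)cc5)coc34)cc2)coc2c(Cl)c(O)ccc12 | target

**Step count and risks**

Total step count: 5 (steps 1 and 5 are one-pot, two-stage operations).
Longest linear sequence: 5 steps, from 1 and 2 to 11; 6 and 9 enter as commercial materials.

Steps most likely to fail:

1. Step 5 (key step). The chromenone carbonyl and the three phenols of 8 may bind BF3 and keep the substrate out of solution, so that acylation stalls at the O-acyl stage. The acylation may also stray onto ring B, and acid 9 may acylate itself. The fallback joins two finished monomers through the other ether bond (O–C4'); it sets out from aryl bromide 5 and returns at 11. Pyrogallol and 4-methoxyphenylacetic acid (both commercial) under the conditions of step 1 should give, through 2-(4-methoxyphenyl)-1-(2,3,4-trihydroxyphenyl)ethan-1-one F1, 7,8-dihydroxy-3-(4-methoxyphenyl)-4H-chromen-4-one F2. Methylation of the more acidic 7-OH (MeI 1 equiv, K2CO3, DMF, rt) should give 8-hydroxy-7-methoxy-3-(4-methoxyphenyl)-4H-chromen-4-one F3. Ullmann-type coupling of F3 with 5 (CuI, picolinic acid, K3PO4, DMSO, 100 °C) should give tri-O-methylbisoflavolin J F4, and BBr3 in CH2Cl2 should then give 11.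

2. Step 3. C–O bond formation with the di-ortho-substituted phenoxide may be slow. Base-induced opening of the pyranone ring at C2, hydrodebromination of 5, or oxidative dimerisation of 6 by traces of air may then win. The fallback forms the ether without metal before any chromenone exists; it sets out from 6 (with 1 for the annulation) and returns at 8. Phenol 6 and 4-fluoroacetophenone (K2CO3, DMSO, 120 °C, SNAr) should give 1-[4-(2,6-dimethoxyphenoxy)phenyl]ethan-1-one F5. A Willgerodt–Kindler reaction (S8, morpholine, 130 °C) should give 2-[4-(2,6-dimethoxyphenoxy)phenyl]-1-(morpholin-4-yl)ethane-1-thione F6, which KOH in aqueous ethanol at reflux, then HCl, should hydrolyse to [4-(2,6-dimethoxyphenoxy)phenyl]acetic acid F7. Acid F7 and an excess of 1 under the conditions of step 1 should give, through 1-(3-chloro-2,4-dihydroxyphenyl)-2-[4-(2,6-dimethoxyphenoxy)phenyl]ethan-1-one F8, 8-chloro-3-[4-(2,6-dimethoxyphenoxy)phenyl]-7-hydroxy-4H-chromen-4-one F9. This relies on the free resorcinol being acylated far faster under BF3 than the non-phenolic dimethoxyarene. BBr3 as in step 4 should then give 8.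

3. Step 1. The chlorine-deactivated resorcinol may be O-acylated without Fries shift or C-acylated only sluggishly, and the formylative ring closure may stop at an open aminomethylene ketone. The fallback builds ring C first and attaches ring B by cross-coupling; it sets out from 1 and returns at 5. Resorcinol 1 and acetic acid (BF3·OEt2, 90 °C) should give 1-(3-chloro-2,4-dihydroxyphenyl)ethan-1-one F10. MeI and K2CO3 in acetone should give 1-(3-chloro-2-hydroxy-4-methoxyphenyl)ethan-1-one F11, because the 2-OH is chelated to the ketone and stays free. DMF dimethyl acetal (95 °C) should give (E)-1-(3-chloro-2-hydroxy-4-methoxyphenyl)-3-(dimethylamino)prop-2-en-1-one F12, and iodine (CHCl3, rt) should cyclise it to 8-chloro-3-iodo-7-methoxy-4H-chromen-4-one F13. Suzuki–Miyaura coupling of F13 with 4-bromophenylboronic acid (Pd(PPh3)4, Na2CO3, DME/H2O, 60 °C) should give 5, since the C3–I bond undergoes oxidative addition far faster than the aryl bromide.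

**Further compounds**

F1 | step 5 | 2-(4-methoxyphenyl)-1-(2,3,4-trihydroxyphenyl)ethan-1-one | COc1ccc(CC(=O)c2ccc(O)c(O)c2O)cc1
F2 | step 5 | 7,8-dihydroxy-3-(4-methoxyphenyl)-4H-chromen-4-one | COc1ccc(cc1)-c1coc2c(O)c(O)ccc2c1=O
F3 | step 5 | 8-hydroxy-7-methoxy-3-(4-methoxyphenyl)-4H-chromen-4-one | COc1ccc(cc1)-c1coc2c(O)c(OC)ccc2c1=O
F4 | step 5 | tri-O-methylbisoflavolin J (8-chloro-7-methoxy-3-[4-[[7-methoxy-3-(4-methoxyphenyl)-4-oxo-4H-chromen-8-yl]oxy]phenyl]-4H-chromen-4-one) | COc1ccc(cc1)-c1coc2c(Oc3ccc(cc3)-c3coc4c(Cl)c(OC)ccc4c3=O)c(OC)ccc2c1=O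
F5 | step 3 | 1-[4-(2,6-dimethoxyphenoxy)phenyl]ethan-1-one | CC(=O)c1ccc(Oc2c(OC)cccc2OC)cc1
F6 | step 3 | 2-[4-(2,6-dimethoxyphenoxy)phenyl]-1-(morpholin-4-yl)ethane-1-thione | S=C(Cc1ccc(Oc2c(OC)cccc2OC)cc1)N1CCOCC1
F7 | step 3 | [4-(2,6-dimethoxyphenoxy)phenyl]acetic acid | OC(=O)Cc1ccc(Oc2c(OC)cccc2OC)cc1
F8 | step 3 | 1-(3-chloro-2,4-dihydroxyphenyl)-2-[4-(2,6-dimethoxyphenoxy)phenyl]ethan-1-one | O=C(Cc1ccc(Oc2c(OC)cccc2OC)cc1)c1ccc(O)c(Cl)c1O
F9 | step 3 | 8-chloro-3-[4-(2,6-dimethoxyphenoxy)phenyl]-7-hydroxy-4H-chromen-4-one | Oc1ccc2c(=O)c(-c3ccc(Oc4c(OC)cccc4OC)cc3)coc2c1Cl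
F10 | step 1 | 1-(3-chloro-2,4-dihydroxyphenyl)ethan-1-one | CC(=O)c1ccc(O)c(Cl)c1O
F11 | step 1 | 1-(3-chloro-2-hydroxy-4-methoxyphenyl)ethan-1-one | CC(=O)c1ccc(OC)c(Cl)c1O
F12 | step 1 | (E)-1-(3-chloro-2-hydroxy-4-methoxyphenyl)-3-(dimethylamino)prop-2-en-1-one | CN(C)/C=C/C(=O)c1ccc(OC)c(Cl)c1O
F13 | step 1 | 8-chloro-3-iodo-7-methoxy-4H-chromen-4-one | COc1ccc2c(=O)c(I)coc2c1Cl
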